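**Retrosynthetic overview**

1. Numbering (Stemona convention): ring A = N4, C1–C3, C9a (pyrrolidine); ring B = N4, C5–C9, C9a (azepane); ring C = C9, C9a, C12, C11, C10 (cyclopentane, ethyl C16–C17 on C10); ring D = O–C11, C12, C13 (CH3, OH), C14 (=O); ring E = O–C18, C19, C20 (CH3), C21 (=O), attached at C3.
2. Enabling feature: C11 is a ring C atom and also the O-bearing γ-carbon of lactone ring D, and its neighbour C10 carries an ethyl group. A carboxyl on C11 can leave as CO2 to give an oxygen-stabilised radical at the atom that must bond to C10, and an E-propenyl group on C9 (C10=C16) serves as both radical acceptor and latent ethyl.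
3. Ring C is trans-fused to ring B, so C9a–C12 is not used as the closing bond (closure onto a planar C9a inside ring B would give the cis fusion). It is made first and intermolecularly, anti to the C9 substituent, and ring C is closed at C10–C11.
4. Disconnections, backwards: C5 lactam carbonyl; C3–C18 (vinylogous Mannich addition of an intact furanone); C13 CH3 and OH (lactone enolate); C10–C11 (decarboxylative 5-exo radical cyclisation); C9a–C12 (decarboxylative Giese addition to an intact butenolide); N4–C5 (lactamisation); C9–C9a (Ireland–Claisen rearrangement, chirality from (S)-but-3-en-2-ol).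
5. Ring order: A (from proline) → B (step 4) → D (brought in as a ring, step 5) → C (step 7, the last ring closure). Ring E is never closed in the route; it is attached as the preformed furanone in step 12.

Key step: step 7

Remark: C9a in 8–10 and C11 in 12–14 are drawn with the expected configuration, but neither is relied on, because both carbons pass through planar radicals (steps 5 and 7).

**Route**

Step 1
Reactants: 1 N-Boc-L-proline; 2 (2S)-but-3-en-2-ol
Product: 3 1-tert-butyl 2-[(2S)-but-3-en-2-yl] (2S)-pyrrolidine-1,2-dicarboxylate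
Conditions: DCC, DMAP (cat.), CH2Cl2, 0 → 23 °C
Reagents that add atoms: none
Why: Steglich esterification (carbodiimide activation, DMAP acyl transfer) should join the acid to the secondary allylic alcohol without touching the carbinol centre, so the (S) centre of 2 that steers step 3 is carried into 3.

Step 2
Reactants: 3 1-tert-butyl 2-[(2S)-but-3-en-2-yl] (2S)-pyrrolidine-1,2-dicarboxylate; 4 hex-5-enoic acid (excess)
Product: 5 (5E,7S)-7-{[(2S)-1-(tert-butoxycarbonyl)pyrrolidine-2-carbonyl]oxy}oct-5-enoic acid
Conditions: second-generation Grubbs catalyst (3 mol%), CH2Cl2, 40 °C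
Reagents that add atoms: none
Why: Olefin cross-metathesis of the monosubstituted alkene of 3 with an excess of the unhindered terminal alkene 4 should give the E-disubstituted alkene (thermodynamic control under the ruthenium carbene) and tolerates the free acid and the carbamate; no stereocentre is formed.

Step 3
Reactants: 5 (5E,7S)-7-{[(2S)-1-(tert-butoxycarbonyl)pyrrolidine-2-carbonyl]oxy}oct-5-enoic acid
Product: 8 (2S)-1-(tert-butoxycarbonyl)-2-[(2E,4R)-7-carboxyhept-2-en-4-yl]pyrrolidine-2-carboxylic acid, via silyl ketene acetal 6 (not isolated), via bis(trimethylsilyl) ester 7 (not isolated)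
Conditions: LiN(iPr)2 (2.3 equiv), THF, −78 °C; Me3SiCl, −78 → 60 °C; then 1 M HCl
Reagents that add atoms: none
Why: Ireland–Claisen rearrangement: the ester enolate (chain carboxylate deprotonated first) is trapped as the silyl ketene acetal, which rearranges suprafacially with the carbinol methyl pseudo-equatorial, so the (S) carbinol centre is relayed to (R)-C9 and an E C10=C16 alkene while the C9–C9a bond and the quaternary C9a are made; the chair transition state of the N,O-chelated ketene acetal should give 9aS as drawn, but this centre is not relied on.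

Step 4
Reactants: 8 (2S)-1-(tert-butoxycarbonyl)-2-[(2E,4R)-7-carboxyhept-2-en-4-yl]pyrrolidine-2-carboxylic acid
Product: 10 (9R,9aS)-5-oxo-9-[(1E)-prop-1-en-1-yl]octahydro-1H-pyrrolo[1,2-a]azepine-9a-carboxylic acid, via amino diacid 9 (not isolated)
Conditions: CF3CO2H, CH2Cl2, 0 → 23 °C; then EDC·HCl, HOAt (cat.), iPr2NEt, DMF (5 mM), 23 °C
Reagents that add atoms: none
Why: Acidolysis of the tert-butyl carbamate and carbodiimide-mediated lactamisation (amide coupling at high dilution) should close the seven-membered ring B through the unhindered chain carboxyl, since the C9a carboxyl is neopentyl-type and cannot lactamise onto its own nitrogen; no stereocentre is touched.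

Step 5
Reactants: 10 (9R,9aS)-5-oxo-9-[(1E)-prop-1-en-1-yl]octahydro-1H-pyrrolo[1,2-a]azepine-9a-carboxylic acid; 11 (5S)-5-(hydroxymethyl)furan-2(5H)-one (2 equiv)
Product: 12 (9R,9aS)-9a-[(2S,3R)-2-(hydroxymethyl)-5-oxooxolan-3-yl]-9-[(1E)-prop-1-en-1-yl]octahydro-5H-pyrrolo[1,2-a]azepin-5-one
Conditions: Ir[dF(CF3)ppy]2(dtbbpy)PF6 (1 mol%), K2HPO4, DMF, blue LEDs, 23 °C
Reagents that add atoms: none
Why: Photoredox decarboxylative Giese addition: the carboxylate is oxidised by the excited iridium complex and loses CO2 to give the planar α-amido radical at C9a, which should add to the β-carbon of butenolide 11 on the face of ring B opposite to the propenyl group on C9 (C9a set, C12 trans to C10 across ring B) and on the face of 11 opposite to its hydroxymethyl group (C12 set), after which the α-carbonyl radical is reduced and protonated.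

Step 6
Reactants: 12 (9R,9aS)-9a-[(2S,3R)-2-(hydroxymethyl)-5-oxooxolan-3-yl]-9-[(1E)-prop-1-en-1-yl]octahydro-5H-pyrrolo[1,2-a]azepin-5-one
Product: 13 (2S,3R)-5-oxo-3-{(9R,9aS)-5-oxo-9-[(1E)-prop-1-en-1-yl]octahydro-1H-pyrrolo[1,2-a]azepin-9a-yl}oxolane-2-carboxylic acid
Conditions: TEMPO (cat.), PhI(OAc)2, MeCN/H2O (1:1), 23 °C
Reagents that add atoms: water, O
Why: Nitroxyl-catalysed oxidation (oxoammonium cycle with PhI(OAc)2 as terminal oxidant, through the aldehyde hydrate) should take the primary alcohol to the acid and leave the alkene, lactam and lactone alone; C11 need not stay configurationally pure because it becomes a planar radical in step 7.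

Step 7
Reactants: 13 (2S,3R)-5-oxo-3-{(9R,9aS)-5-oxo-9-[(1E)-prop-1-en-1-yl]octahydro-1H-pyrrolo[1,2-a]azepin-9a-yl}oxolane-2-carboxylic acid
Product: 15 (9R,9aS,10R,11S,12R)-10-ethyl tetracyclic lactam lactone (rings A–D; C5 and C14 carbonyls; C13 unsubstituted), via N-(acyloxy)phthalimide 14 (not isolated)
Conditions: N-hydroxyphthalimide, iPrN=C=NiPr, DMAP (cat.), CH2Cl2, 23 °C; then [Ru(bpy)3](PF6)2 (1 mol%), diethyl 2,6-dimethyl-1,4-dihydropyridine-3,5-dicarboxylate (1.5 equiv), iPr2NEt, blue LEDs, 23 °C
Reagents that add atoms: none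
Why: Carbodiimide coupling converts the acid into the N-(acyloxy)phthalimide 14; the excited ruthenium complex is reduced by the dihydropyridine to the monovalent complex, which transfers an electron to 14, and the radical anion breaks down to phthalimide anion, CO2 and the C11 radical, stabilised by the ring D oxygen; this radical adds to C10 of the propenyl group and the secondary C16 radical takes a hydrogen atom from the dihydropyridine, so that the acceptor ends as the C16–C17 ethyl group. The closest known reaction type is the reductive decarboxylative radical cyclisation of redox-active N-(acyloxy)phthalimide esters under visible light, the modern form of the Barton decarboxylative cyclisation. Ring C closes in the 5-exo-trig mode. C11 is controlled by ring strain, because rings C and D can only be cis-fused, so the planar radical bonds on the face of the C12–C9a bond whichever C11 epimer of 13 is used; C10 is controlled by a chair-like transition state in which C9–H eclipses the C10=C16 bond (allylic 1,3-strain), which places C16 anti to C8 on C9 and anti to the lactone oxygen on C11. The step needs ring closure to be faster than hydrogen transfer to C11 and 5-exo to beat 6-endo attack: the dihydropyridine is a slow hydrogen donor, the radical and the alkene are held five atoms apart on the C9a–C9 bond, and exo attack on the 1,2-disubstituted alkene is the kinetically normal course.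

Step 8
Reactants: 15 (9R,9aS,10R,11S,12R)-10-ethyl tetracyclic lactam lactone
Product: 16 (13S)-13-methyl derivative of 15
Conditions: LiN(iPr)2 (1.05 equiv), THF, −78 °C; MeI, −78 → −40 °C
Reagents that add atoms: iodomethane, CI
Why: Kinetic lithium enolate alkylation: the lactone α-CH2 (C13) is clearly more acidic than the lactam α-CH2 (C6), and the enolate should take the methyl group on the convex face of the cis-fused C/D bicycle; this C13 configuration is provisional, as step 9 passes through the enolate again.

Step 9
Reactants: 16 (13S)-13-methyl derivative of 15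
Product: 17 (9R,9aS,10R,11S,12R,13S)-13-hydroxy-13-methyl derivative of 15
Conditions: KN(SiMe3)2 (1.1 equiv), THF, −78 °C; 2-(benzenesulfonyl)-3-phenyloxaziridine; NH4Cl (aq)
Reagents that add atoms: 2-(benzenesulfonyl)-3-phenyloxaziridine, O=S(=O)(N1OC1c1ccccc1)c1ccccc1
Why: Enolate hydroxylation with an N-sulfonyloxaziridine: the tetrasubstituted potassium enolate should accept oxygen on the convex face of the cis-fused C/D bicycle, anti to C9a, which puts the hydroxyl cis to H12 and turns the methyl group to the concave face (13S).

Step 10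
Reactants: 17 (9R,9aS,10R,11S,12R,13S)-13-hydroxy-13-methyl derivative of 15
Product: 18 3-methoxy derivative of 17 (N,O-acetal, both C3 epimers)
Conditions: graphite anode, Pt cathode, undivided cell, Et4NOTs, MeOH, constant current (2.5 F/mol), 0 °C
Reagents that add atoms: methanol, CO
Why: Shono oxidation (anodic α-methoxylation of an amide through the N-acyliminium ion): C3 is the only hydrogen-bearing carbon on nitrogen, C9a being quaternary, so the N,O-acetal can form only there; its configuration is lost again in step 12.

Step 11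
Reactants: 19 3-methylfuran-2(5H)-one
Product: 20 3-methyl-2-{[tri(propan-2-yl)silyl]oxy}furan
Conditions: iPr3SiOTf, Et3N, CH2Cl2, 0 °C
Reagents that add atoms: tri(propan-2-yl)silyl trifluoromethanesulfonate, CC(C)[Si](C(C)C)(C(C)C)OS(=O)(=O)C(F)(F)F
Why: Soft enolisation and O-silylation of the butenolide with silyl triflate and triethylamine gives the aromatic 2-silyloxyfuran, the nucleophile for step 12; no stereocentre is involved.

Step 12
Reactants: 18 3-methoxy derivative of 17; 20 3-methyl-2-{[tri(propan-2-yl)silyl]oxy}furan (1.5 equiv)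
Product: 21 (3S)-3-[(2S)-4-methyl-5-oxo-2,5-dihydrofuran-2-yl] derivative of 17 (C18 = S)
Conditions: iPr3SiOTf (0.2 equiv), CH2Cl2, −78 °C
Reagents that add atoms: none
Why: Vinylogous Mannich reaction: the silyl triflate ionises 18 to the C3 N-acyliminium ion, which the silyloxyfuran attacks through its C5; the furan should approach from the face of H12, anti to the C8–C6 chain of the trans-fused azepanone that lies under the other face of ring A (3S), and the open transition state usual for silyloxyfurans and cyclic N-acyliminium ions should give the threo pair (18S).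

Step 13
Reactants: 21 (3S)-3-[(2S)-4-methyl-5-oxo-2,5-dihydrofuran-2-yl] derivative of 17
Product: 22 5-oxo derivative (ring B lactam) of the target, (3S,9R,9aS,10R,11S,12R,13S,18S,20S)
Conditions: H2 (1 atm), Pd/C, EtOAc, 23 °C
Reagents that add atoms: none
Why: Heterogeneous catalytic hydrogenation of the trisubstituted butenolide alkene from the face of ring E opposite to its C18 substituent should give the cis-2,4-disubstituted γ-lactone (20S); nothing else in 21 is reducible under these conditions.

Step 14
Reactants: 22 5-oxo derivative (ring B lactam) of the target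
Product: 23 CNP0260919.2 (target), (3S,9R,9aS,10R,11S,12R,13S,18S,20S)
Conditions: Zn(OAc)2 (10 mol%), (EtO)3SiH (3 equiv), THF, 40 °C; then NH4F, MeOH
Reagents that add atoms: none
Why: Zinc-catalysed hydrosilylation of the tertiary amide (through the O-silyl hemiaminal and the iminium ion) should reduce the lactam carbonyl to CH2 while the two lactones, which react far more slowly with this catalyst, survive; the silyl ether formed at the tertiary hydroxyl is cleaved by fluoride on work-up and no stereocentre is touched.

**Compound list**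

1 | (2S)-1-(tert-butoxycarbonyl)pyrrolidine-2-carboxylic acid (N-Boc-L-proline) | CC(C)(C)OC(=O)N1CCC[C@H]1C(=O)O | starting material
2 | (2S)-but-3-en-2-ol | C[C@H](O)C=C | starting material
3 | 1-tert-butyl 2-[(2S)-but-3-en-2-yl] (2S)-pyrrolidine-1,2-dicarboxylate | CC(C)(C)OC(=O)N1CCC[C@H]1C(=O)O[C@@H](C)C=C | intermediate
4 | hex-5-enoic acid | C=CCCCC(=O)O | starting material
5 | (5E,7S)-7-{[(2S)-1-(tert-butoxycarbonyl)pyrrolidine-2-carbonyl]oxy}oct-5-enoic acid | CC(C)(C)OC(=O)N1CCC[C@H]1C(=O)O[C@@H](C)/C=C/CCCC(=O)O | intermediate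
6 | silyl ketene acetal: O-trimethylsilyl ketene acetal of the prolinate ester of 5, chain acid as trimethylsilyl ester | CC(C)(C)OC(=O)N1CCCC1=C(O[Si](C)(C)C)O[C@@H](C)/C=C/CCCC(=O)O[Si](C)(C)C | intermediate
7 | bis(trimethylsilyl) ester of 8 | CC(C)(C)OC(=O)N1CCC[C@@]1(C(=O)O[Si](C)(C)C)[C@@H](/C=C/C)CCCC(=O)O[Si](C)(C)C | intermediate
8 | (2S)-1-(tert-butoxycarbonyl)-2-[(2E,4R)-7-carboxyhept-2-en-4-yl]pyrrolidine-2-carboxylic acid | CC(C)(C)OC(=O)N1CCC[C@@]1(C(=O)O)[C@@H](/C=C/C)CCCC(=O)O | intermediate
9 | (2S)-2-[(2E,4R)-7-carboxyhept-2-en-4-yl]pyrrolidine-2-carboxylic acid (trifluoroacetate salt in the flask) | N1CCC[C@@]1(C(=O)O)[C@@H](/C=C/C)CCCC(=O)O | intermediate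
10 | (9R,9aS)-5-oxo-9-[(1E)-prop-1-en-1-yl]octahydro-1H-pyrrolo[1,2-a]azepine-9a-carboxylic acid (rings A and B) | OC(=O)[C@@]12CCCN1C(=O)CCC[C@@H]2/C=C/C | intermediate
11 | (5S)-5-(hydroxymethyl)furan-2(5H)-one | O=C1C=C[C@@H](CO)O1 | starting material
12 | (9R,9aS)-9a-[(2S,3R)-2-(hydroxymethyl)-5-oxooxolan-3-yl]-9-[(1E)-prop-1-en-1-yl]octahydro-5H-pyrrolo[1,2-a]azepin-5-one | O=C1C[C@H]([C@@]23CCCN2C(=O)CCC[C@@H]3/C=C/C)[C@@H](CO)O1 | intermediate
13 | (2S,3R)-5-oxo-3-{(9R,9aS)-5-oxo-9-[(1E)-prop-1-en-1-yl]octahydro-1H-pyrrolo[1,2-a]azepin-9a-yl}oxolane-2-carboxylic acid | O=C1C[C@H]([C@@]23CCCN2C(=O)CCC[C@@H]3/C=C/C)[C@@H](C(=O)O)O1 | intermediate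
14 | 1,3-dioxoisoindolin-2-yl ester of 13 (N-(acyloxy)phthalimide) | O=C1C[C@H]([C@@]23CCCN2C(=O)CCC[C@@H]3/C=C/C)[C@@H](C(=O)ON4C(=O)c5ccccc5C4=O)O1 | intermediate
15 | (9R,9aS,10R,11S,12R)-10-ethyl tetracyclic lactam lactone: rings A–D, C5 lactam carbonyl, rings C and D cis-fused, C13 = CH2 | CC[C@H]1[C@@H]2OC(=O)C[C@@H]2[C@@]23CCCN2C(=O)CCC[C@H]13 | intermediate
16 | (13S)-13-methyl derivative of 15 | CC[C@H]1[C@@H]2OC(=O)[C@@H](C)[C@@H]2[C@@]23CCCN2C(=O)CCC[C@H]13 | intermediate
17 | (9R,9aS,10R,11S,12R,13S)-13-hydroxy-13-methyl derivative of 15 | CC[C@H]1[C@@H]2OC(=O)[C@@](C)(O)[C@@H]2[C@@]23CCCN2C(=O)CCC[C@H]13 | intermediate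
18 | 3-methoxy derivative of 17 (N,O-acetal, C3 epimers) | CC[C@H]1[C@@H]2OC(=O)[C@@](C)(O)[C@@H]2[C@@]23CCC(OC)N2C(=O)CCC[C@H]13 | intermediate
19 | 3-methylfuran-2(5H)-one | CC1=CCOC1=O | starting material
20 | 3-methyl-2-{[tri(propan-2-yl)silyl]oxy}furan | Cc1ccoc1O[Si](C(C)C)(C(C)C)C(C)C | intermediate
21 | (3S)-3-[(2S)-4-methyl-5-oxo-2,5-dihydrofuran-2-yl] derivative of 17 (3S,18S; ring E as butenolide) | CC[C@H]1[C@@H]2OC(=O)[C@@](C)(O)[C@@H]2[C@@]23CC[C@@H]([C@@H]4C=C(C)C(=O)O4)N2C(=O)CCC[C@H]13 | intermediate
22 | 5-oxo derivative (ring B lactam) of the target, (3S,9R,9aS,10R,11S,12R,13S,18S,20S) | CC[C@H]1[C@@H]2OC(=O)[C@@](C)(O)[C@@H]2[C@@]23CC[C@@H]([C@@H]4C[C@H](C)C(=O)O4)N2C(=O)CCC[C@H]13 | intermediate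
23 | CNP0260919.2, (3S,9R,9aS,10R,11S,12R,13S,18S,20S) | CC[C@H]1[C@@H]2OC(=O)[C@@](C)(O)[C@@H]2[C@@]23CC[C@@H]([C@@H]4C[C@H](C)C(=O)O4)N2CCCC[C@H]13 | target

**Step count and risks**

Total step count: 14. Longest linear sequence: 13 steps (steps 1–10 and 12–14; step 11 makes the furan reagent).

Steps most likely to fail:

1. Step 5. Addition of the fully substituted C9a radical to the butenolide may be slow, so that hydrogen capture (plain decarboxylation) takes over, or the radical may be attacked on the face syn to the propenyl group, which would lead into the cis B/C series. Fallback (sets out from 10, returns to 12): the C9a centre made in the Ireland–Claisen step is kept and the bond C11–C12 is made instead of C9a–C12. Acid 10 is reduced through its mixed anhydride (iBuOCOCl, N-methylmorpholine; NaBH4) to the 9a-hydroxymethyl lactam F1, oxidised with Dess–Martin periodinane to the 9a-carbaldehyde F2 and homologated by Horner–Wadsworth–Emmons olefination ((EtO)2P(O)CH2CO2Et, NaH) to the E-enoate F3, in which the carboxyl carbon of 10 has become C12. Decarboxylative Giese addition of the α-oxy radical from 2,2-dimethyl-1,3-dioxolane-4-carboxylic acid (same iridium photocatalyst) to C12 gives the dioxolane ester F4. Aqueous acid (TsOH, MeOH–H2O) removes the acetonide and the secondary hydroxyl lactonises onto the ethyl ester, which gives 12 together with its C11 epimer, equally usable because C11 is planar in step 7. This variant relies on the 9aS configuration predicted for the Claisen product, and C12 is set by 1,2-induction from C9a in the radical addition, which would have to be checked.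

2. Step 7. Hydrogen transfer to the C11 radical may occur before ring closure (giving the uncyclised, decarboxylated lactone), or face selectivity at C10 may be insufficient. Fallback (sets out from 13, returns to 15): the ring is closed by a cation instead of a radical. Oxidative decarboxylation of 13 with Pb(OAc)4 gives the C11 acetate F5 (acyloxy acetal, C11 epimers); cross-metathesis with allyltrimethylsilane (second-generation Grubbs catalyst) turns the propenyl group into the allylsilane F6. BF3·OEt2 then ionises the acetate to the lactone-derived acyloxocarbenium ion, which is trapped by the allylsilane in an intramolecular Hosomi–Sakurai reaction (5-exo, cis C/D fusion enforced, vinyl group on the exo face) to give the 10-vinyl tetracycle F7; hydrogenation over Pd/C gives 15.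

3. Step 12. Facial selectivity of the furan addition at C3 may be poor (attack on the azepanone face), which would give the side chain with C3 and C18 both inverted. Fallback (sets out from 18, returns to 21): C3 is then fixed by hydride delivery instead of carbon–carbon bond formation. The adduct formed from 18 and 20 on the wrong face, the (3R,18R) diastereomer of 21 F8, is submitted again to anodic methoxylation, which can now take place only at C3 and gives the 3-methoxy-3-furanonyl N,O-acetal F9. Et3SiH with BF3·OEt2 (ionic hydrogenation of the C3 ketiminium ion) delivers hydride to the same open face that the furan had used and so inverts C3. The butenolide γ-centre C18 is then equilibrated with Et3N through the hydroxyfuran tautomer, and the threo isomer 21 is separated from its C18 epimer, which is recycled.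

**Further compounds**

F1 | step 5 | 9a-(hydroxymethyl)-9-[(1E)-prop-1-en-1-yl]octahydro-5H-pyrrolo[1,2-a]azepin-5-one (configuration as in 10) | OC[C@@]12CCCN1C(=O)CCC[C@@H]2/C=C/C
F2 | step 5 | 5-oxo-9-[(1E)-prop-1-en-1-yl]octahydro-1H-pyrrolo[1,2-a]azepine-9a-carbaldehyde (configuration as in 10) | O=C[C@@]12CCCN1C(=O)CCC[C@@H]2/C=C/C
F3 | step 5 | ethyl (2E)-3-{5-oxo-9-[(1E)-prop-1-en-1-yl]octahydro-1H-pyrrolo[1,2-a]azepin-9a-yl}prop-2-enoate (configuration as in 10) | CCOC(=O)/C=C/[C@@]12CCCN1C(=O)CCC[C@@H]2/C=C/C
F4 | step 5 | ethyl 3-(2,2-dimethyl-1,3-dioxolan-4-yl)-3-{5-oxo-9-[(1E)-prop-1-en-1-yl]octahydro-1H-pyrrolo[1,2-a]azepin-9a-yl}propanoate (C12 as in 12, dioxolane carbon as epimers) | CCOC(=O)C[C@@H](C1COC(C)(C)O1)[C@@]23CCCN2C(=O)CCC[C@@H]3/C=C/C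
F5 | step 7 | C11 acetate: 13 with the carboxyl replaced by acetoxy (C11 epimers) | O=C1C[C@H]([C@@]23CCCN2C(=O)CCC[C@@H]3/C=C/C)C(OC(C)=O)O1
F6 | step 7 | allylsilane: F5 with the propenyl group replaced by (1E)-3-(trimethylsilyl)prop-1-en-1-yl | O=C1C[C@H]([C@@]23CCCN2C(=O)CCC[C@@H]3/C=C/C[Si](C)(C)C)C(OC(C)=O)O1
F7 | step 7 | 10-vinyl analogue of 15 (9R,9aS,10R,11S,12R) | C=C[C@H]1[C@@H]2OC(=O)C[C@@H]2[C@@]23CCCN2C(=O)CCC[C@H]13
F8 | step 12 | (3R,18R) diastereomer of 21 | CC[C@H]1[C@@H]2OC(=O)[C@@](C)(O)[C@@H]2[C@@]23CC[C@H]([C@H]4C=C(C)C(=O)O4)N2C(=O)CCC[C@H]13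
F9 | step 12 | 3-methoxy-3-(4-methyl-5-oxo-2,5-dihydrofuran-2-yl) N,O-acetal derived from F8 (C3 and C18 as mixtures) | CC[C@H]1[C@@H]2OC(=O)[C@@](C)(O)[C@@H]2[C@@]23CCC(OC)(C4C=C(C)C(=O)O4)N2C(=O)CCC[C@H]13
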